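**Retrosynthetic overview**
- Target ⇒ hydrogenolysis of two aryl benzyl ethers ⇒ threo-(7R,8R) arylglycerol arm from an Evans syn-glycolate aldol (aryloxyacetyl imide + O-benzylvanillin), then reductive removal of the auxiliary.
- Aryloxyacetyl imide ⇒ Williamson etherification of a mono-phenolic (3R,4R)-dibenzylbutyrolactone with a chloroacetyl oxazolidinone.
- trans-Dibenzyl lactone ⇒ α-benzylation, then decarboxylation of an α-methoxycarbonyl β-benzyl lactone (C3 set trans to C4 under thermodynamic control).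
- β-Benzyl lactone ester ⇒ CuI-catalysed aryl Grignard opening of a cyclopropane-fused lactone ⇒ dimethyl malonate + (R)-epichlorohydrin.
- Ring order: cyclopropane and γ-lactone are formed together in step 1; the cyclopropane is opened in step 2 and the lactone is kept; the benzene rings and the auxiliary ring are bought.

Assumption: compounds 1, 2, 6, 9, 14, 15 and 18 are taken as inexpensive catalogue chemicals.

**Step 1**
Reactants: 1 dimethyl malonate; 2 (R)-epichlorohydrin
Product: 5 methyl (1S,5R)-2-oxo-3-oxabicyclo[3.1.0]hexane-1-carboxylate, via epoxy malonate 3 (not isolated), via cyclopropylmethoxide 4 (not isolated)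
Conditions: NaOMe (1.0 equiv), MeOH, 0 → 65 °C, 16 h
Reagents that add atoms: none
Why: Tandem alkylation/3-exo-tet cyclopropanation/lactonisation: the malonate anion opens the epoxide of 2 at CH2, the alkoxide expels chloride to give 3, the re-formed malonate anion closes the cyclopropane with inversion at the stereocentre, and alkoxide 4 lactonises onto the cis ester, so both rings form in one operation and the chirality of 2 fixes C5 as R while the cis fusion fixes C1 as S.

**Step 2**
Reactants: 5 methyl (1S,5R)-2-oxo-3-oxabicyclo[3.1.0]hexane-1-carboxylate; 6 1-(benzyloxy)-4-bromo-2-methoxybenzene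
Product: 8 methyl (3S,4R)-4-[4-(benzyloxy)-3-methoxybenzyl]-2-oxooxolane-3-carboxylate, via arylmagnesium bromide 7 (not isolated)
Conditions: 6, Mg, THF, 40 °C; then 5, CuI (10 mol%), THF, −40 → −20 °C; 1 M HCl
Reagents that add atoms: none
Why: CuI-catalysed homoconjugate (SN2-type) addition of the aryl Grignard reagent to the doubly activated cyclopropane occurs at the unsubstituted CH2 and cleaves the C1–C6 bond, leaving the former C5 (now lactone C4, R) untouched; C3 is epimerisable, settles mainly trans, and is quaternised in step 4.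

**Step 3**
Reactants: 9 vanillyl alcohol
Product: 10 4-(bromomethyl)-2-methoxyphenyl acetate
Conditions: acetyl bromide (2.5 equiv), CH2Cl2, 0 °C → rt
Reagents that add atoms: acetyl bromide CC(=O)Br
Why: Acetyl bromide acetylates the phenol and converts the electron-rich benzylic alcohol (via its acetate and HBr) into the bromide in one pot, the O-acetyl group suppressing quinone-methide formation so the bromide can be handled; no stereocentre is involved.

**Step 4**
Reactants: 8 methyl (3S,4R)-4-[4-(benzyloxy)-3-methoxybenzyl]-2-oxooxolane-3-carboxylate; 10 4-(bromomethyl)-2-methoxyphenyl acetate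
Product: 11 methyl (3R,4R)-3-(4-acetoxy-3-methoxybenzyl)-4-[4-(benzyloxy)-3-methoxybenzyl]-2-oxooxolane-3-carboxylate
Conditions: NaH (1.05 equiv), THF/DMF (4:1), 0 °C; then 10, 0 °C → rt
Reagents that add atoms: none
Why: SN2 C-alkylation of the stabilised sodium enolate of the malonate-type lactone by the reactive benzylic bromide; the electrophile enters anti to the C4 benzyl group to give the (3R,4R) quaternary centre, whose configuration is in any case erased in step 5.

**Step 5**
Reactants: 11 methyl (3R,4R)-3-(4-acetoxy-3-methoxybenzyl)-4-[4-(benzyloxy)-3-methoxybenzyl]-2-oxooxolane-3-carboxylate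
Product: 13 (3R,4R)-4-[4-(benzyloxy)-3-methoxybenzyl]-3-(4-hydroxy-3-methoxybenzyl)oxolan-2-one, via acetoxy lactone 12 (not isolated)
Conditions: LiCl (3 equiv), DMSO/H2O (10:1), 140 °C; 1 M HCl work-up
Reagents that add atoms: none
Why: Krapcho dealkoxycarbonylation (chloride SN2 at the ester methyl, loss of CO2, protonation of the lactone enolate), with the hydroxide released cleaving the aryl acetate of 12; C3 is set under thermodynamic control trans to the C4 benzyl group (3R), and any cis isomer equilibrates in the basic medium.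

**Step 6**
Reactants: 14 (4S)-4-benzyl-1,3-oxazolidin-2-one; 15 chloroacetyl chloride
Product: 16 (4S)-4-benzyl-3-(chloroacetyl)-1,3-oxazolidin-2-one
Conditions: n-BuLi (1.0 equiv), THF, −78 °C; then 15, −78 → 0 °C
Reagents that add atoms: none
Why: N-Acylation of the lithiated oxazolidinone by the acid chloride, acyl substitution being far faster than displacement of the α-chloride at −78 °C; the auxiliary stereocentre is untouched.

**Step 7**
Reactants: 13 (3R,4R)-4-[4-(benzyloxy)-3-methoxybenzyl]-3-(4-hydroxy-3-methoxybenzyl)oxolan-2-one; 16 (4S)-4-benzyl-3-(chloroacetyl)-1,3-oxazolidin-2-one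
Product: 17 (4S)-4-benzyl-3-[(4-{[(3R,4R)-4-[4-(benzyloxy)-3-methoxybenzyl]-2-oxooxolan-3-yl]methyl}-2-methoxyphenoxy)acetyl]-1,3-oxazolidin-2-one
Conditions: K2CO3 (1.5 equiv), NaI (10 mol%), acetone, rt → 45 °C
Reagents that add atoms: none
Why: Williamson ether synthesis in which the phenoxide of 13 displaces the activated α-halide of 16 (iodide catalysis) under mild carbonate conditions that leave the thermodynamically trans lactone unchanged; no new stereocentre is formed.

**Step 8**
Reactants: 17 (4S)-4-benzyl-3-[(4-{[(3R,4R)-4-[4-(benzyloxy)-3-methoxybenzyl]-2-oxooxolan-3-yl]methyl}-2-methoxyphenoxy)acetyl]-1,3-oxazolidin-2-one; 18 4-(benzyloxy)-3-methoxybenzaldehyde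
Product: 20 (4S)-4-benzyl-3-[(2S,3R)-3-[4-(benzyloxy)-3-methoxyphenyl]-2-(4-{[(3R,4R)-4-[4-(benzyloxy)-3-methoxybenzyl]-2-oxooxolan-3-yl]methyl}-2-methoxyphenoxy)-3-hydroxypropanoyl]-1,3-oxazolidin-2-one, via boron enolate 19 (not isolated)
Conditions: n-Bu2BOTf (1.3 equiv), iPr2NEt (1.5 equiv), CH2Cl2, −78 → 0 °C; then 18, −78 → 0 °C; pH 7 buffer, MeOH, 30% H2O2, 0 °C
Reagents that add atoms: none
Why: Evans boron-mediated syn-glycolate aldol in which soft enolisation gives the Z enolate 19 (the lactone is not enolised), which reacts through a closed Zimmerman–Traxler transition state on the face away from the auxiliary benzyl group, setting the aryloxy carbon (2S in the imide, 8R after reduction) and the carbinol carbon (3R) in the syn, i.e. threo, relationship.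

**Step 9**
Reactants: 20 (4S)-4-benzyl-3-[(2S,3R)-3-[4-(benzyloxy)-3-methoxyphenyl]-2-(4-{[(3R,4R)-4-[4-(benzyloxy)-3-methoxybenzyl]-2-oxooxolan-3-yl]methyl}-2-methoxyphenoxy)-3-hydroxypropanoyl]-1,3-oxazolidin-2-one
Product: 21 (3R,4R)-4-[4-(benzyloxy)-3-methoxybenzyl]-3-(4-{[(1R,2R)-1-[4-(benzyloxy)-3-methoxyphenyl]-1,3-dihydroxypropan-2-yl]oxy}-3-methoxybenzyl)oxolan-2-one
Conditions: NaBH4 (2 equiv), THF/H2O (4:1), 0 °C → rt
Reagents that add atoms: none
Why: Chemoselective borohydride reduction of the activated N-acyl oxazolidinone (assisted by the β-hydroxyl) to the primary alcohol with release of the auxiliary, the much less electrophilic γ-lactone being left intact at this temperature; no stereocentre is touched.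

**Step 10**
Reactants: 21 (3R,4R)-4-[4-(benzyloxy)-3-methoxybenzyl]-3-(4-{[(1R,2R)-1-[4-(benzyloxy)-3-methoxyphenyl]-1,3-dihydroxypropan-2-yl]oxy}-3-methoxybenzyl)oxolan-2-one
Product: 22 (3R,4R)-3-(4-{[(1R,2R)-1,3-dihydroxy-1-(4-hydroxy-3-methoxyphenyl)propan-2-yl]oxy}-3-methoxybenzyl)-4-(4-hydroxy-3-methoxybenzyl)oxolan-2-one
Conditions: H2 (1 atm), 10% Pd/C, EtOAc/MeOH, rt
Reagents that add atoms: none
Why: Catalytic hydrogenolysis under neutral conditions cleaves the two aryl benzyl ethers much faster than the secondary benzylic alcohol or the alkyl aryl ether, so the target is released with all four stereocentres intact.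

**Compound list**
1 | dimethyl malonate | COC(=O)CC(=O)OC | starting material
2 | (R)-epichlorohydrin, (2R)-2-(chloromethyl)oxirane | ClC[C@H]1CO1 | starting material
3 | dimethyl 2-{[(2R)-oxiran-2-yl]methyl}propanedioate (formed in the flask) | COC(=O)C(C[C@@H]1CO1)C(=O)OC | intermediate
4 | sodium [(1R)-2,2-bis(methoxycarbonyl)cyclopropyl]methanolate (formed in the flask) | COC(=O)C1(C(=O)OC)C[C@H]1C[O-].[Na+] | intermediate
5 | methyl (1S,5R)-2-oxo-3-oxabicyclo[3.1.0]hexane-1-carboxylate | COC(=O)[C@]12C[C@H]1COC2=O | intermediate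
6 | 1-(benzyloxy)-4-bromo-2-methoxybenzene | COc1cc(Br)ccc1OCc1ccccc1 | starting material
7 | [4-(benzyloxy)-3-methoxyphenyl]magnesium bromide (formed in the flask) | COc1cc([Mg]Br)ccc1OCc1ccccc1 | intermediate
8 | methyl (3S,4R)-4-[4-(benzyloxy)-3-methoxybenzyl]-2-oxooxolane-3-carboxylate (major trans epimer; C3 epimerisable) | COC(=O)[C@@H]1[C@@H](Cc2ccc(OCc3ccccc3)c(OC)c2)COC1=O | intermediate
9 | vanillyl alcohol, 4-(hydroxymethyl)-2-methoxyphenol | COc1cc(CO)ccc1O | starting material
10 | 4-(bromomethyl)-2-methoxyphenyl acetate | COc1cc(CBr)ccc1OC(C)=O | intermediate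
11 | methyl (3R,4R)-3-(4-acetoxy-3-methoxybenzyl)-4-[4-(benzyloxy)-3-methoxybenzyl]-2-oxooxolane-3-carboxylate | COC(=O)[C@@]1(Cc2ccc(OC(C)=O)c(OC)c2)[C@@H](Cc2ccc(OCc3ccccc3)c(OC)c2)COC1=O | intermediate
12 | 4-{[(3R,4R)-4-[4-(benzyloxy)-3-methoxybenzyl]-2-oxooxolan-3-yl]methyl}-2-methoxyphenyl acetate (formed in the flask) | COc1cc(C[C@H]2COC(=O)[C@@H]2Cc2ccc(OC(C)=O)c(OC)c2)ccc1OCc1ccccc1 | intermediate
13 | (3R,4R)-4-[4-(benzyloxy)-3-methoxybenzyl]-3-(4-hydroxy-3-methoxybenzyl)oxolan-2-one | COc1cc(C[C@H]2COC(=O)[C@@H]2Cc2ccc(O)c(OC)c2)ccc1OCc1ccccc1 | intermediate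
14 | (4S)-4-benzyl-1,3-oxazolidin-2-one | O=C1N[C@@H](Cc2ccccc2)CO1 | starting material
15 | chloroacetyl chloride | ClCC(Cl)=O | starting material
16 | (4S)-4-benzyl-3-(chloroacetyl)-1,3-oxazolidin-2-one | ClCC(=O)N1[C@@H](Cc2ccccc2)COC1=O | intermediate
17 | (4S)-4-benzyl-3-[(4-{[(3R,4R)-4-[4-(benzyloxy)-3-methoxybenzyl]-2-oxooxolan-3-yl]methyl}-2-methoxyphenoxy)acetyl]-1,3-oxazolidin-2-one | COc1cc(C[C@H]2COC(=O)[C@@H]2Cc2ccc(OCC(=O)N3[C@@H](Cc4ccccc4)COC3=O)c(OC)c2)ccc1OCc1ccccc1 | intermediate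
18 | 4-(benzyloxy)-3-methoxybenzaldehyde (O-benzylvanillin) | COc1cc(C=O)ccc1OCc1ccccc1 | starting material
19 | Z-configured di-n-butylboron enolate of 17 (formed in the flask) | COc1cc(C[C@H]2COC(=O)[C@@H]2Cc2ccc(O/C=C(\OB(CCCC)CCCC)N3[C@@H](Cc4ccccc4)COC3=O)c(OC)c2)ccc1OCc1ccccc1 | intermediate
20 | (4S)-4-benzyl-3-[(2S,3R)-3-[4-(benzyloxy)-3-methoxyphenyl]-2-(4-{[(3R,4R)-4-[4-(benzyloxy)-3-methoxybenzyl]-2-oxooxolan-3-yl]methyl}-2-methoxyphenoxy)-3-hydroxypropanoyl]-1,3-oxazolidin-2-one | COc1cc(C[C@H]2COC(=O)[C@@H]2Cc2ccc(O[C@H](C(=O)N3[C@@H](Cc4ccccc4)COC3=O)[C@H](O)c3ccc(OCc4ccccc4)c(OC)c3)c(OC)c2)ccc1OCc1ccccc1 | intermediate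
21 | (3R,4R)-4-[4-(benzyloxy)-3-methoxybenzyl]-3-(4-{[(1R,2R)-1-[4-(benzyloxy)-3-methoxyphenyl]-1,3-dihydroxypropan-2-yl]oxy}-3-methoxybenzyl)oxolan-2-one | COc1cc(C[C@H]2COC(=O)[C@@H]2Cc2ccc(O[C@H](CO)[C@H](O)c3ccc(OCc4ccccc4)c(OC)c3)c(OC)c2)ccc1OCc1ccccc1 | intermediate
22 | (3R,4R)-3-(4-{[(1R,2R)-1,3-dihydroxy-1-(4-hydroxy-3-methoxyphenyl)propan-2-yl]oxy}-3-methoxybenzyl)-4-(4-hydroxy-3-methoxybenzyl)oxolan-2-one | COc1cc(C[C@H]2COC(=O)[C@@H]2Cc2ccc(O[C@H](CO)[C@H](O)c3ccc(O)c(OC)c3)c(OC)c2)ccc1O | target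

**Total step count:** 10.
**Longest linear sequence:** 8 steps (1, 2, 4, 5, 7, 8, 9, 10); steps 3 and 6 are one-step side branches.

**Three steps most likely to fail**

Step 7. The phenoxide of 13 may attack the exocyclic imide carbonyl of 16, or 16 may degrade under carbonate, instead of clean displacement of chloride. The fallback reverses the order of bond formation, making the aryl ether bond with a robust ester and the N-acyl bond last. It sets out from 13: tert-butyl bromoacetate and K2CO3 in acetone give the tert-butyl aryloxyacetate F1. TFA in CH2Cl2 then gives the aryloxyacetic acid F2. Activation as the pivaloyl mixed anhydride (PivCl, Et3N, THF, −20 °C) and acylation of 14 in the presence of LiCl returns to the route at 17; step 6 is then not needed.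

Step 8. The electron-rich aldehyde 18 is sluggish, so the boron aldol of the densely functionalised imide may stall, revert, or lose syn selectivity. The fallback replaces the aldol bond formation by C-acylation followed by stereoselective ketone reduction. It sets out from 17: LiN(SiMe3)2 in THF at −78 °C, then 4-(benzyloxy)-3-methoxybenzoyl chloride, gives the β-keto imide F3, whose aryloxy-bearing carbon is configurationally labile. Asymmetric transfer hydrogenation with dynamic kinetic resolution (RuCl[(S,S)-TsDPEN](p-cymene), HCO2H/Et3N, rt; ligand sense chosen to give the 3R carbinol) delivers the syn (2S,3R) alcohol and returns to the route at 20.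

Step 9. Borohydride may also reduce the γ-lactone, or the basic medium may trigger retro-aldol cleavage. The fallback swaps discrimination by electrophilicity for discrimination by functional-group class. It sets out from 20: LiOH/H2O2 in THF/H2O at 0 °C, then Na2SO3 and acidification to pH 2 (which re-closes any opened lactone), gives the carboxylic acid F4 and recovered 14. BH3·SMe2 in THF (0 °C → rt) reduces the free acid far faster than the lactone and returns to the route at 21.

**Further compounds**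
F1 | step 7 | tert-butyl (4-{[(3R,4R)-4-[4-(benzyloxy)-3-methoxybenzyl]-2-oxooxolan-3-yl]methyl}-2-methoxyphenoxy)acetate | COc1cc(C[C@H]2COC(=O)[C@@H]2Cc2ccc(OCC(=O)OC(C)(C)C)c(OC)c2)ccc1OCc1ccccc1
F2 | step 7 | (4-{[(3R,4R)-4-[4-(benzyloxy)-3-methoxybenzyl]-2-oxooxolan-3-yl]methyl}-2-methoxyphenoxy)acetic acid | COc1cc(C[C@H]2COC(=O)[C@@H]2Cc2ccc(OCC(=O)O)c(OC)c2)ccc1OCc1ccccc1
F3 | step 8 | (4S)-4-benzyl-3-[(2RS)-3-[4-(benzyloxy)-3-methoxyphenyl]-2-(4-{[(3R,4R)-4-[4-(benzyloxy)-3-methoxybenzyl]-2-oxooxolan-3-yl]methyl}-2-methoxyphenoxy)-3-oxopropanoyl]-1,3-oxazolidin-2-one | COc1cc(C[C@H]2COC(=O)[C@@H]2Cc2ccc(OC(C(=O)N3[C@@H](Cc4ccccc4)COC3=O)C(=O)c3ccc(OCc4ccccc4)c(OC)c3)c(OC)c2)ccc1OCc1ccccc1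
F4 | step 9 | (2S,3R)-3-[4-(benzyloxy)-3-methoxyphenyl]-2-(4-{[(3R,4R)-4-[4-(benzyloxy)-3-methoxybenzyl]-2-oxooxolan-3-yl]methyl}-2-methoxyphenoxy)-3-hydroxypropanoic acid | COc1cc(C[C@H]2COC(=O)[C@@H]2Cc2ccc(O[C@H](C(=O)O)[C@H](O)c3ccc(OCc4ccccc4)c(OC)c3)c(OC)c2)ccc1OCc1ccccc1
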